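The numbers in the tables are simulated with made-up constants, and the scatter is random.

In this closed, stirred vessel, starting material and coupling partner join to a loose adduct while product appears, and coupling partner is the limiting reagent by charge in cedar and in ash.

| flask | starting material | coupling partner | remark | time |
|---|---|---|---|---|
| ochre | 10 mM | 6.2 mM | run made earlier |  |
| grey | 10 mM | 9.2 mM | run made earlier |  |
| cedar | 10 mM | 6.00 mM |  | 8.0 h |
| ash | 10 mM | 5.00 mM |  | 8.0 h |

- ochre (time / h: starting material / %, product / %, loose adduct / %): 1.00: 76.2, 1.8, 21.1; 3.00: 73.1, 4.8, 20.0; 5.00: 70.7, 7.8, 19.0; 8.00: 67.0, 10.7, 17.3
- grey (time / h: starting material / %, product / %, loose adduct / %): 1.00: 66.9, 2.4, 29.9; 3.00: 62.9, 6.7, 27.8; 5.00: 60.4, 10.9, 25.1; 8.00: 56.1, 13.7, 22.6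

(each reading ± 0.5 percentage points)

- a reading or a percentage of product counts all its forms, free or not
- a reading of starting material is of its free form alone

- which of these there is most of at the end, counted by the starting material in it, cedar (product / loose adduct / starting material)
- which of these there is most of at the end, counted by the starting material in it, ash (product / loose adduct / starting material)
- final amount of the leader among these, as a percentage of the starting material charged, in cedar
- final amount of the leader among these, as a percentage of the starting material charged, in ash

What stays still while the readings drift? I take free coupling partner as its charge less adduct less product, then divide adduct by free starting material times free partner. This reads 0.0708 mM⁻¹ in ochre at 1.00 h, 0.0759 mM⁻¹ in ochre at 8.00 h and 0.0723 mM⁻¹ in grey at 8.00 h. So I take the mean of the two readings at 8.00 h, 0.0741 mM⁻¹, and freeze it as the holding constant, the usual pre-equilibrium constant, adduct over free starting material times free partner.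

How much has moved past the adduct by then? Per adduct at 8.00 h, the starting material that is neither free nor adduct reads 0.925 on the mean of ochre and grey, and product reads 0.612.

What does that leave at 8.0 h? I carry both ratios to the smaller partner charges, which is a stretch beyond the two runs. Each free amount is then its charge less a multiple of the adduct, and the holding constant gives a quadratic. My reckoning gives cedar 1.67 mM of adduct and 67.9% free starting material. Ash gets 1.44 mM of adduct and 72.3% free starting material.

The forecast says “Free starting material leads in every run, so it should also lead in cedar and ash.” It puts starting material at 68% in cedar and 72.6% in ash.

Cedar gives 68.0% and ash 72.4%, with starting material leading in each.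

    starting material + coupling partner ⇌ loose adduct (K = 75.0 M⁻¹, k = 805 M⁻¹ h⁻¹)
    loose adduct → product (k = 0.0740 h⁻¹)
    starting material + product ⇌ idle adduct, settled at all times (K = 90.9 M⁻¹)

Idle adduct, which counts double in these percentages, stands at 8.58% in cedar and 7.65% in ash at 8.00 h, or 0.522 and 0.540 of the loose adduct. In cedar, 54% of the partner charge is free, so the holding constant predicts 0.240 adduct per free starting material, and the flask shows 0.242. A neighbour of cedar charged with 24 mM of coupling partner keeps 72.8% of that charge free at 8.00 h, which predicts 1.29 adduct per free starting material, and it holds 37.8% adduct against 28.9% free starting material.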